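**Strategy.** Tabularin is disconnected at the aryl–oxygen bond O1–C8a of the pyranone ring C. C8a lies on ring A ortho to C4a, the carbon that bears the C4 carbonyl, so a 1-(2-bromoaryl)-1,3-diketone already contains every carbon of the flavone. A copper-catalysed intramolecular O-arylation of its enolate forms O1–C8a and closes ring C in one operation. The site of the bromine alone fixes the 5,6,7-oxygenation pattern, so two phenols never have to be told apart. The precursor is an open-chain diketone with bromine at the future C8a, methoxymethyl ethers on the future O5 and O7, methoxy at C6, and a 2,4,5-trimethoxybenzoyl terminus.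

Key step: step 8

Remarks on the chemistry:
- Atom and ring labels follow flavone numbering (ring A benzo, ring C pyranone, ring B the 2-aryl group).
- Steps 1 and 4 each functionalise two equivalent phenols, so two equivalents of the acyl chloride and of the chloromethyl ether end up in the respective product.
- The bromine is introduced while the phenols are pivalate esters. The copper dibromide stage releases HBr in hot aqueous methanol, which methoxymethyl ethers would not survive, so the acetal ethers are installed afterwards.
- The aldol adduct is made and used as a racemate; its stereocentre is erased by the oxidation that follows.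

Step 1
Reactants: 1 2-methoxybenzene-1,3-diol; 2 2,2-dimethylpropanoyl chloride (pivaloyl chloride)
Product: 3 2-methoxy-1,3-phenylene bis(2,2-dimethylpropanoate)
Conditions: 2 (2.3 equiv), Et3N (3 equiv), DMAP (5 mol %), CH2Cl2, 0 °C to rt
Reagents that add atoms: 2,2-dimethylpropanoyl chloride, CC(C)(C)C(=O)Cl (the second equivalent of 2; each of the two phenols takes up one acyl group)
Why: DMAP-catalysed O-acylation (esterification) of two unhindered, equivalent phenols with two equivalents of the acyl chloride is routine, and pivalates carry no aromatic C–H bond, withstand the acidic copper stage of step 2 and damp the reactivity of ring A towards electrophilic bromine.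

Step 2
Reactants: 3 2-methoxy-1,3-phenylene bis(2,2-dimethylpropanoate)
Product: 5 5-bromo-2-methoxy-1,3-phenylene bis(2,2-dimethylpropanoate), via aryl pinacol boronate 4 (not isolated)
Conditions: B2pin2 (1.0 equiv), [Ir(OMe)(cod)]2 (1.5 mol %), 4,4'-di-tert-butyl-2,2'-bipyridine (3 mol %), THF, 80 °C; evaporate; CuBr2 (3 equiv), MeOH/H2O 1:1, 80 °C
Reagents that add atoms: copper dibromide CuBr2, Br[Cu]Br; bis(pinacolato)diboron B2pin2, CC1(C)OB(OC1(C)C)B1OC(C)(C)C(C)(C)O1 (its boron stays only in intermediate 4)
Why: Iridium-catalysed C–H borylation is sterically controlled and should select C5, the only C–H without an ortho substituent, and the copper-mediated bromodeboronation (transmetalation from boron to copper, then C–Br bond formation at the same carbon) converts that boronate into a bromide on an arene that keeps its mirror symmetry.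

Step 3
Reactants: 5 5-bromo-2-methoxy-1,3-phenylene bis(2,2-dimethylpropanoate)
Product: 6 5-bromo-2-methoxybenzene-1,3-diol
Conditions: NaOMe (2.5 equiv), MeOH, 0 °C to rt, N2; then dilute aq. HCl to pH 4
Reagents that add atoms: none
Why: Methoxide-mediated transesterification (acyl substitution with a phenoxide leaving group) should release both phenols and leaves the aryl bromide untouched.

Step 4
Reactants: 6 5-bromo-2-methoxybenzene-1,3-diol; 7 chloromethyl methyl ether
Product: 8 5-bromo-2-methoxy-1,3-bis(methoxymethoxy)benzene
Conditions: 7 (3 equiv), i-Pr2NEt (4 equiv), CH2Cl2, 0 °C to rt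
Reagents that add atoms: chloromethyl methyl ether, COCCl (the second equivalent of 7; each of the two phenols takes up one methoxymethyl group)
Why: O-Alkylation of the two equivalent phenols with two equivalents of the α-chloro ether (Williamson-type ether synthesis through an oxocarbenium-like electrophile) is standard, and the resulting acetal ethers tolerate every basic step ahead while serving as directing groups for the metalation.

Step 5
Reactants: 8 5-bromo-2-methoxy-1,3-bis(methoxymethoxy)benzene
Product: 10 6-bromo-3-methoxy-2,4-bis(methoxymethoxy)benzaldehyde, via aryllithium 9 (not isolated)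
Conditions: LDA [LiN(i-Pr)2] (1.15 equiv), THF, −78 °C, 1 h; DMF (3 equiv), −78 to −40 °C; AcOH, then H2O
Reagents that add atoms: N,N-dimethylformamide, CN(C)C=O
Why: Directed ortho-metalation with a lithium amide deprotonates instead of exchanging the halogen, the only kind of ring proton present is flanked by bromine and a coordinating methoxymethoxy group, and formylation of the resulting aryllithium with DMF at low temperature should outpace loss of LiBr, so a single aldehyde results.

Step 6
Reactants: 10 6-bromo-3-methoxy-2,4-bis(methoxymethoxy)benzaldehyde; 11 1-(2,4,5-trimethoxyphenyl)ethanone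
Product: 13 3-[6-bromo-3-methoxy-2,4-bis(methoxymethoxy)phenyl]-3-hydroxy-1-(2,4,5-trimethoxyphenyl)propan-1-one (racemate), via lithium enolate 12 (not isolated)
Conditions: 11 (1.25 equiv), LDA [LiN(i-Pr)2] (1.2 equiv), THF, −78 °C, 45 min; add 10 (1.0 equiv), −78 °C, 1 h; AcOH at −78 °C
Reagents that add atoms: none
Why: Directed (crossed) aldol addition of a preformed lithium enolate to a non-enolisable aldehyde is fast and clean at −78 °C, and the carbinol stereocentre, formed without control as a racemate, is removed in step 7.

Step 7
Reactants: 13 3-[6-bromo-3-methoxy-2,4-bis(methoxymethoxy)phenyl]-3-hydroxy-1-(2,4,5-trimethoxyphenyl)propan-1-one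
Product: 14 1-[6-bromo-3-methoxy-2,4-bis(methoxymethoxy)phenyl]-3-(2,4,5-trimethoxyphenyl)propane-1,3-dione
Conditions: IBX (2 equiv), EtOAc, 75 °C
Reagents that add atoms: none
Why: Hypervalent-iodine oxidation of a β-hydroxy ketone with 2-iodoxybenzoic acid (IBX oxidation) is a reliable way to 1,3-diketones, stops at that stage and is mild enough for the acetal ethers and the aryl bromide.

Step 8
Reactants: 14 1-[6-bromo-3-methoxy-2,4-bis(methoxymethoxy)phenyl]-3-(2,4,5-trimethoxyphenyl)propane-1,3-dione
Product: 15 6-methoxy-5,7-bis(methoxymethoxy)-2-(2,4,5-trimethoxyphenyl)-4H-chromen-4-one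
Conditions: CuI (10 mol %), 1,10-phenanthroline (20 mol %), Cs2CO3 (2.0 equiv), DMF (0.05 M), 90 °C, N2
Reagents that add atoms: none
Why: Cs2CO3 turns the enolised diketone into its caesium enolate, which binds monovalent copper carrying 1,10-phenanthroline; oxidative addition into the C8a–Br bond, kept within reach by the ortho acyl tether, gives a trivalent copper aryl enolate, and C–O reductive elimination forms O1–C8a and regenerates monovalent copper. The closest known reaction type is the Ullmann-type copper-catalysed intramolecular O-arylation of 1-(2-haloaryl)-1,3-diketones to flavones. Ring C closes as a six-membered ring in 6-exo mode at the sp2 carbon C8a, with the oxygen on C2 as nucleophile and bromide departing outside the new ring. No stereocentre is formed. The step needs O- over C-arylation and a single direction of closure: attack through C3 or through the C4 oxygen would need a four-membered ring, and the other ortho oxygen of ring A is capped as a methoxymethyl ether, so the position of the bromine alone secures the 5,6,7-pattern. Working at 0.05 M under dry nitrogen should hold back intermolecular arylation and retro-Claisen cleavage.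

Step 9
Reactants: 15 6-methoxy-5,7-bis(methoxymethoxy)-2-(2,4,5-trimethoxyphenyl)-4H-chromen-4-one
Product: 16 tabularin, 5,7-dihydroxy-6-methoxy-2-(2,4,5-trimethoxyphenyl)-4H-chromen-4-one
Conditions: 3 M HCl in MeOH, THF co-solvent, 50 °C
Reagents that add atoms: none
Why: Acid-catalysed acetal cleavage (transacetalisation to methanol via the oxocarbenium ion) removes both methoxymethyl groups, whereas the four aryl methyl ethers and the pyranone are inert to dilute HCl at this temperature.

**Compound list**

1 | 2-methoxybenzene-1,3-diol | COc1c(O)cccc1O | starting material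
2 | 2,2-dimethylpropanoyl chloride | CC(C)(C)C(=O)Cl | starting material
3 | 2-methoxy-1,3-phenylene bis(2,2-dimethylpropanoate) | COc1c(OC(=O)C(C)(C)C)cccc1OC(=O)C(C)(C)C | intermediate
4 | 2-methoxy-5-(4,4,5,5-tetramethyl-1,3,2-dioxaborolan-2-yl)-1,3-phenylene bis(2,2-dimethylpropanoate) (not isolated) | COc1c(OC(=O)C(C)(C)C)cc(B2OC(C)(C)C(C)(C)O2)cc1OC(=O)C(C)(C)C | intermediate
5 | 5-bromo-2-methoxy-1,3-phenylene bis(2,2-dimethylpropanoate) | COc1c(OC(=O)C(C)(C)C)cc(Br)cc1OC(=O)C(C)(C)C | intermediate
6 | 5-bromo-2-methoxybenzene-1,3-diol | COc1c(O)cc(Br)cc1O | intermediate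
7 | chloromethyl methyl ether | COCCl | starting material
8 | 5-bromo-2-methoxy-1,3-bis(methoxymethoxy)benzene | COCOc1cc(Br)cc(OCOC)c1OC | intermediate
9 | [6-bromo-3-methoxy-2,4-bis(methoxymethoxy)phenyl]lithium (not isolated) | [Li]c1c(Br)cc(OCOC)c(OC)c1OCOC | intermediate
10 | 6-bromo-3-methoxy-2,4-bis(methoxymethoxy)benzaldehyde | COCOc1cc(Br)c(C=O)c(OCOC)c1OC | intermediate
11 | 1-(2,4,5-trimethoxyphenyl)ethanone | CC(=O)c1cc(OC)c(OC)cc1OC | starting material
12 | lithium 1-(2,4,5-trimethoxyphenyl)ethen-1-olate (not isolated) | [Li]OC(=C)c1cc(OC)c(OC)cc1OC | intermediate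
13 | 3-[6-bromo-3-methoxy-2,4-bis(methoxymethoxy)phenyl]-3-hydroxy-1-(2,4,5-trimethoxyphenyl)propan-1-one (racemate) | COCOc1cc(Br)c(C(O)CC(=O)c2cc(OC)c(OC)cc2OC)c(OCOC)c1OC | intermediate
14 | 1-[6-bromo-3-methoxy-2,4-bis(methoxymethoxy)phenyl]-3-(2,4,5-trimethoxyphenyl)propane-1,3-dione | COCOc1cc(Br)c(C(=O)CC(=O)c2cc(OC)c(OC)cc2OC)c(OCOC)c1OC | intermediate
15 | 6-methoxy-5,7-bis(methoxymethoxy)-2-(2,4,5-trimethoxyphenyl)-4H-chromen-4-one | COCOc1cc2oc(-c3cc(OC)c(OC)cc3OC)cc(=O)c2c(OCOC)c1OC | intermediate
16 | tabularin, 5,7-dihydroxy-6-methoxy-2-(2,4,5-trimethoxyphenyl)-4H-chromen-4-one | COc1cc(OC)c(-c2cc(=O)c3c(O)c(OC)c(O)cc3o2)cc1OC | target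

Total step count: 9
Longest linear sequence: 9 steps (1 to 16; ketone 11 enters at step 6)

**Steps most likely to fail**

1. Step 8. What may go wrong: oxidative addition may be slow because the aryl bromide is electron-rich and its activating acyl group is twisted out of the ring plane by two ortho neighbours, so protodebromination or base-induced retro-Claisen cleavage of the diketone could take over. Fallback: the sequence sets out from 14 and puts the oxygen on C8a first, then closes ring C at O1–C2 by cyclodehydration. Miyaura borylation (Pd(dppf)Cl2, B2pin2, KOAc, dioxane, 90 °C) should give 1-[3-methoxy-2,4-bis(methoxymethoxy)-6-(4,4,5,5-tetramethyl-1,3,2-dioxaborolan-2-yl)phenyl]-3-(2,4,5-trimethoxyphenyl)propane-1,3-dione F1. Oxidation with NaBO3·4H2O in THF/H2O at rt should give 1-[6-hydroxy-3-methoxy-2,4-bis(methoxymethoxy)phenyl]-3-(2,4,5-trimethoxyphenyl)propane-1,3-dione F2, which equilibrates with its cyclic hemiketal. Catalytic pyridinium p-toluenesulfonate in toluene at 80 °C should then dehydrate it, and the route is rejoined at 15. The oxygen still enters at the carbon that carried bromine and the other ortho oxygen stays capped, so the regiochemical argument is kept.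

2. Step 2. What may go wrong: a pivalate may be partly lost in the hot acidic copper dibromide medium, followed by nuclear bromination of the freed phenol, or the borylation may stay incomplete. Fallback: the sequence sets out from 1 and places the bromine ortho to a formyl group by directed lithiation, with no boron and no ester detour. Twofold methoxymethylation (7, i-Pr2NEt, CH2Cl2) should give 2-methoxy-1,3-bis(methoxymethoxy)benzene F3. Directed ortho-lithiation (n-BuLi, TMEDA, THF, 0 °C) and DMF should give 3-methoxy-2,4-bis(methoxymethoxy)benzaldehyde F4. Addition of LiN(Me)CH2CH2NMe2 masks the aldehyde in situ as lithium [2-(dimethylamino)ethyl](methyl)amino[3-methoxy-2,4-bis(methoxymethoxy)phenyl]methanolate F5, whose chelating side chain directs a second lithiation (n-BuLi, THF, −20 °C) to the C–H next to the masked formyl group. Quenching with 1,2-dibromotetrachloroethane at −78 °C and aqueous work-up should give 10, where the route is rejoined. This sequence is shorter, but it is held in reserve because the methoxymethoxy-directed neighbouring C–H competes for the second lithiation, whereas the symmetric bromoarene of the main route leaves no choice.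

3. Step 5. What may go wrong: the ortho-bromoaryllithium may lose LiBr to an aryne, or pass bromine from ring to ring, before DMF traps it. Fallback: the sequence sets out from 6 and replaces the organolithium by electrophilic aromatic substitution. Vilsmeier–Haack formylation (POCl3, DMF, MeCN, 0 °C to rt; aqueous hydrolysis) should give 6-bromo-2,4-dihydroxy-3-methoxybenzaldehyde F6. This is the only possible regioisomer, because both free ring positions are equivalent and each is ortho to one hydroxyl and para to the other. Twofold methoxymethylation (7, NaH, DMF, 0 °C to rt) should then give 10, where the route is rejoined; step 4 is bypassed.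

**Further compounds**

F1 | step 8 | 1-[3-methoxy-2,4-bis(methoxymethoxy)-6-(4,4,5,5-tetramethyl-1,3,2-dioxaborolan-2-yl)phenyl]-3-(2,4,5-trimethoxyphenyl)propane-1,3-dione | COCOc1cc(B3OC(C)(C)C(C)(C)O3)c(C(=O)CC(=O)c2cc(OC)c(OC)cc2OC)c(OCOC)c1OC
F2 | step 8 | 1-[6-hydroxy-3-methoxy-2,4-bis(methoxymethoxy)phenyl]-3-(2,4,5-trimethoxyphenyl)propane-1,3-dione | COCOc1cc(O)c(C(=O)CC(=O)c2cc(OC)c(OC)cc2OC)c(OCOC)c1OC
F3 | step 2 | 2-methoxy-1,3-bis(methoxymethoxy)benzene | COCOc1cccc(OCOC)c1OC
F4 | step 2 | 3-methoxy-2,4-bis(methoxymethoxy)benzaldehyde | COCOc1ccc(C=O)c(OCOC)c1OC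
F5 | step 2 | lithium [2-(dimethylamino)ethyl](methyl)amino[3-methoxy-2,4-bis(methoxymethoxy)phenyl]methanolate (racemate, not isolated) | COCOc1ccc(C(O[Li])N(C)CCN(C)C)c(OCOC)c1OC
F6 | step 5 | 6-bromo-2,4-dihydroxy-3-methoxybenzaldehyde | COc1c(O)cc(Br)c(C=O)c1O
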